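**Assumption:** the target is the all-cis (2R,3R,6S) piperidine as drawn; Boc-D-alaninal (used fresh, it epimerises on storage), 12-bromo-1-dodecene and (E)-4-acetoxy-3-methoxycinnamic acid are taken as purchasable.

## Retrosynthetic overview
1. Target ⇒ N-Boc-cassine + O-acetylferulic acid (esterification at O-3, then one acidic unmasking of ArOAc and N-Boc).
2. Methyl ketone ⇒ terminal alkene (Tsuji–Wacker), so the side chain enters as a C12 alkenyl Grignard.
3. Piperidine (the only ring formed that is kept) ⇒ N1=C6 cyclic imine from a δ-amino ketone, reduced to the 2,6-cis isomer (sets C6).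
4. δ-Amino ketone ⇒ γ-lactone + Grignard; the lactone is a transient ring, formed first and opened in step 2.
5. Lactone ⇒ Boc-D-alaninal (supplies C2) + propanoate homoenolate, added under chelation control (sets C3).

## Route

**Step 1**
Reactants: **1** Boc-D-alaninal, tert-butyl N-[(2R)-1-oxopropan-2-yl]carbamate; **2** ethyl 3-iodopropanoate
Product: **3** tert-butyl N-{(1R)-1-[(2R)-5-oxooxolan-2-yl]ethyl}carbamate (syn/threo amino-lactone)
Conditions: 2, Zn–Cu, PhMe/DMA, 60 °C; TiCl3(Oi-Pr), CH2Cl2, −40 °C; add 1, −40 → −20 °C; then cat. AcOH, PhMe, 80 °C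
Reagents that add atoms: ethyl 3-iodopropanoate, ICCC(=O)OCC (delivers CH2CH2C=O; OEt is lost on lactonisation)
Why: Titanium homoenolate addition to the aldehyde under Cram-chelate control (Ti bridges C=O and NHBoc, attack anti to CH3) gives the syn amino alcohol, so the new carbinol is R; the γ-hydroxy ester then lactonises.

**Step 2**
Reactants: **3**; **4** 12-bromo-1-dodecene
Product: **5** tert-butyl N-[(2R,3R)-3-hydroxy-6-oxooctadec-17-en-2-yl]carbamate (exists largely as its cyclic 5-membered hemiketal)
Conditions: 4, Mg, THF (→ RMgBr, 2.2 equiv); add to 3, THF, −78 → −40 °C; cold NH4Cl quench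
Reagents that add atoms: dodec-11-enylmagnesium bromide from 4, C=CCCCCCCCCCCBr
Why: Mono-addition of a Grignard to a lactone: the first equivalent deprotonates NHBoc, the second adds to C=O, and the magnesium hemiketal is stable at low temperature so the ketone appears only on quench; no stereocentre is touched.

**Step 3**
Reactants: **5**
Product: **6** (2R,3R,6S)-6-(dodec-11-en-1-yl)-2-methylpiperidin-3-ol
Conditions: TFA/CH2Cl2 (1:4), 0 °C, 1 h; evaporate; Et3N, MeOH, rt; NaBH4, −40 → 0 °C
Reagents that add atoms: none
Why: Boc removal lets the δ-amino ketone condense to the six-membered cyclic imine (intramolecular reductive amination). Axial hydride attack on the half-chair (2-Me pseudo-equatorial, 3-OH axial, attack anti to both) gives the all-cis piperidine, so C6 is S; NaBH4 leaves the alkene alone.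

**Step 4**
Reactants: **6**
Product: **7** tert-butyl (2R,3R,6S)-6-(dodec-11-en-1-yl)-3-hydroxy-2-methylpiperidine-1-carboxylate
Conditions: Boc2O (3 equiv), Et3N, MeOH, 50 °C, 24 h (no DMAP)
Reagents that add atoms: di-tert-butyl dicarbonate, CC(C)(C)OC(=O)OC(=O)OC(C)(C)C
Why: Carbamate protection of the hindered secondary amine; without DMAP the amine reacts in preference to the secondary alcohol, and N-Boc blocks N-acylation and Pd coordination in later steps.

**Step 5**
Reactants: **7**
Product: **8** N-Boc-(−)-cassine, tert-butyl (2R,3R,6S)-3-hydroxy-2-methyl-6-(11-oxododecyl)piperidine-1-carboxylate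
Conditions: PdCl2 (10 mol %), CuCl (1 equiv), O2 (1 atm), DMF/H2O 7:1, rt
Reagents that add atoms: water, O (source of the ketone oxygen)
Why: Tsuji–Wacker oxidation of the remote terminal alkene gives the methyl ketone with Markovnikov selectivity; the free secondary OH and the carbamate are tolerated.

**Step 6**
Reactants: **8**; **9** (E)-4-acetoxy-3-methoxycinnamic acid (O-acetylferulic acid)
Product: **10** tert-butyl (2R,3R,6S)-3-{[(2E)-3-(4-acetoxy-3-methoxyphenyl)prop-2-enoyl]oxy}-2-methyl-6-(11-oxododecyl)piperidine-1-carboxylate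
Conditions: 9, (COCl)2, cat. DMF, CH2Cl2, 0 °C → rt; concentrate; then 8, Et3N, DMAP, CH2Cl2, 0 °C → rt
Reagents that add atoms: O-acetylferuloyl chloride from 9, COc1cc(/C=C/C(=O)O)ccc1OC(C)=O
Why: DMAP-catalysed acylation of the C3 alcohol by the acid chloride; this is acylation at oxygen, so C3 keeps its R configuration and the E-alkene is carried through.

**Step 7**
Reactants: **10**
Product: **11** (+)-3-O-feruloylcassine (target)
Conditions: HCl (≈2–3 M, from AcCl) in MeOH, 0 °C → rt; then H2O (10 vol %), 30 min; NaHCO3 work-up to pH ≈ 8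
Reagents that add atoms: none
Why: Acidolysis removes the Boc group and acid-catalysed methanolysis removes the unhindered phenolic acetate, while the hindered, conjugated secondary ferulate ester reacts far more slowly. The amine stays protonated (no acetyl or feruloyl transfer to N), and the water step reverses any dimethyl ketal formed at the ketone.

## Compound list
1 | Boc-D-alaninal, tert-butyl N-[(2R)-1-oxopropan-2-yl]carbamate | C[C@@H](NC(=O)OC(C)(C)C)C=O | starting material
2 | ethyl 3-iodopropanoate | CCOC(=O)CCI | starting material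
3 | tert-butyl N-{(1R)-1-[(2R)-5-oxooxolan-2-yl]ethyl}carbamate | C[C@@H](NC(=O)OC(C)(C)C)[C@H]1CCC(=O)O1 | intermediate
4 | 12-bromo-1-dodecene | C=CCCCCCCCCCCBr | starting material
5 | tert-butyl N-[(2R,3R)-3-hydroxy-6-oxooctadec-17-en-2-yl]carbamate (open form of the hemiketal) | C[C@@H](NC(=O)OC(C)(C)C)[C@H](O)CCC(=O)CCCCCCCCCCC=C | intermediate
6 | (2R,3R,6S)-6-(dodec-11-en-1-yl)-2-methylpiperidin-3-ol | O[C@@H]1CC[C@H](CCCCCCCCCCC=C)N[C@@H]1C | intermediate
7 | tert-butyl (2R,3R,6S)-6-(dodec-11-en-1-yl)-3-hydroxy-2-methylpiperidine-1-carboxylate | O[C@@H]1CC[C@H](CCCCCCCCCCC=C)N(C(=O)OC(C)(C)C)[C@@H]1C | intermediate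
8 | N-Boc-(−)-cassine | O[C@@H]1CC[C@H](CCCCCCCCCCC(C)=O)N(C(=O)OC(C)(C)C)[C@@H]1C | intermediate
9 | (E)-4-acetoxy-3-methoxycinnamic acid | COc1cc(/C=C/C(=O)O)ccc1OC(C)=O | starting material
10 | N-Boc-3-O-(4-O-acetylferuloyl)cassine | COc1cc(/C=C/C(=O)O[C@@H]2CC[C@H](CCCCCCCCCCC(C)=O)N(C(=O)OC(C)(C)C)[C@@H]2C)ccc1OC(C)=O | intermediate
11 | (+)-3-O-feruloylcassine | COc1cc(/C=C/C(=O)O[C@@H]2CC[C@H](CCCCCCCCCCC(C)=O)N[C@@H]2C)ccc1O | target

## Summary
Total steps: 7. Longest linear sequence: 7 (from 1).

Three steps most likely to fail, each with a fallback that changes the approach: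

- **Step 1** (syn selectivity of the homoenolate addition; epimerisable aldehyde). Fallback: set both centres by reagent control instead. Sharpless asymmetric aminohydroxylation of ethyl crotonate [(DHQD)2PHAL, BocNClNa] gives ethyl (2S,3R)-3-(Boc-amino)-2-hydroxybutanoate; N,O-acetonide, DIBAL, Ph3P=CHCO2Et, H2/Pd-C and acid then converge on lactone 3.
- **Step 2** (over-addition to, or enolisation of, the lactone). Fallback: change the electrophile. Open 3 with Me(MeO)NH·HCl/AlMe3 to the γ-hydroxy Weinreb amide, protect as the TBS ether, then add the Grignard (single addition is enforced by the chelated intermediate); the silyl ether is removed with acid before the imine reduction.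
- **Step 7** (removing ArOAc and Boc without losing the ferulate ester). Fallback: avoid phenol protection altogether. Acylate 8 with Meldrum's acid (PhMe, 90 °C) to the malonate half-ester, run a Knoevenagel–Doebner condensation with vanillin (pyridine, cat. piperidine) to build the E-ferulate with its free phenol, then remove only the Boc group with TFA.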